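Count how long the uncatalysed step needs to start the autocatalytic one.

the same everywhere: starting material 20 mM; time 40 h
- Thursday's: temperature 100 °C
- Friday's: temperature 125 °C

    starting material + 2 product → 3 product (k1 = 570 M⁻² h⁻¹, Ea1 = 67.0 kJ mol⁻¹)
    starting material → product (k2 = 0.0032 h⁻¹, Ea2 = 124 kJ mol⁻¹)
    2 starting material → homo dimer (k3 = 0.011 M⁻¹ h⁻¹, Ea3 = 100 kJ mol⁻¹)
    crystals ⇌ product, rate k4*(cs4 - [product]) while solid is left; crystals form when [product] > cs4 (cs4 = 7.2 mM, k4 = 7.6 h⁻¹)
    (constants at 100 °C)

- which of these there is most of at the end, counted by the starting material in it, Thursday's (starting material / product)
- which of these there is most of at the end, counted by the starting material in it, Friday's (starting material / product)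
- amount of the one of these that there is most of at the end, in percent of the starting material charged, Thursday's
- amount of the one of these that there is most of at the end, in percent of the starting material charged, Friday's

- percent here means starting material units held: one homo dimer counts as two
- what is said of product includes crystals
- two of one species on the left: rate k times its square, two consumed each time
- crystals is a solid; its amount is given per volume of the solution
- the constants hold at 100 °C; other temperatures follow from the activation energies

Call the second step the plain step and the first the autocatalytic step. With no product present, the plain step on Thursday's opens at 0.0640 mM h⁻¹. The two run equally fast when dissolved product stands at a certain level, the square root of k2/k1, which is 2.37 mM on Thursday's. On Thursday's, the level divided by the opening rate gives 37.0 h. This is the take-off time, your induction period; it equals 1/(charge × square root of k1·k2).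

On Friday's, the constant of the autocatalytic step becomes 2210 M⁻² h⁻¹ and that of the plain step 0.0394 h⁻¹.

Now take two extreme versions. In the first, the autocatalytic step is absent. In the second, product sits at its solubility from the start, so starting material decays pseudo-first-order. The real flasks start like the first and move towards the second. I set the dimer step aside: on Thursday's it opens at 4.40 × 10⁻⁴ h⁻¹, slower than the plain step's 0.0032 h⁻¹.

| Flask | Take-off time | Starting material left at the end, first version | Starting material left at the end, second version |
|---|---|---|---|
| Thursday's | 37.0 h | 88.0% | 27.0% |
| Friday's | 5.36 h | 20.7% | 0.211% |

Thursday's take-off time is close to its 40 h, so that flask stays near the first version. I grant the autocatalytic step as much as the plain step made, which leaves 76.0% starting material. Friday's take-off time is shorter than 40 h, so that flask runs near the second version. The lifetime of starting material at the second version's rate on Friday's is 6.49 h, and the time after take-off holds 5.34 lifetimes. Counted from the full charge, my estimate leaves 0.481%.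

The forecast gives starting material at 80.5% on Thursday's and product at 97.7% on Friday's, holding that “the autocatalysis is limited by that solubility”.

The simulation gives starting material at 80.4% on Thursday's, higher than my figure, and product at 97.7% on Friday's, with 0.343% starting material left. On Thursday's, the level is 11.8% of the charge, and product stands at 6.79% after 20.0 h and 18.1% after 40.0 h.

Now charge Thursday's flask with 80 mM. The level stays the same, but the take-off time drops to 9.26 h, a quarter of Thursday's. In that flask, the time after take-off holds 1.01 lifetimes at the second version's rate. Counted from the full charge, my estimate leaves 36.5%. That flask gives 33.1% starting material, and product now holds the most, at 63.3%, of which crystals are 54.1%.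

The constants were drawn at random within sensible limits; the result is computed.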